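**Strategy.** The depside ester between ring A O4 and ring B C1' is formed late, and everything rests on making the ring B acid from a symmetric 5-chloro-1,3-dialkoxy-2-methylbenzene. In ring B the C1' carboxyl carbon and the C2' methyl carbon are neighbours and lie next to the C6' oxygen. This is the pattern a 3-alkoxyaryne leaves when a carbon nucleophile enters at its far end and an electrophile enters next to oxygen. One operation thus forms the C2'–CH3 and C1'–CO2H bonds from the aryne, CH3Li and CO2. The two ring B oxygens are carried as isopropyl ethers, so a single BCl3 treatment ends the route.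

Key step: step 4

**Remarks before the steps**

- Numbering: ring A is C1 (CO2CH3), C2 (OH), C3 (CH3), C4 (O-acyl), C5 (CH3), C6 (CH3). Ring B is C1' (C=O), C2' (CH3), C3' (Cl), C4' (OH), C5' (CH3), C6' (OH). The target has no stereocentre.
- Remark on ring A: the target SMILES shows three methyl groups on ring A (C3, C5, C6). Commercial methyl atratate carries only the C3 and C6 methyls, so the C5 methyl is added in steps 6 and 7 before the coupling.
- Remark on the ether groups: isopropyl ethers play the same directing and inductive role as methyl ethers in the aryne step and tolerate the organolithium, iridium and copper steps. They are removed by BCl3 under conditions that should spare both esters and the aryl chloride. Benzyl ethers are avoided because their phenyl rings would be borylated in step 2 and their removal would need hydrogenation beside an aryl chloride.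
- Assumption: 2-methylresorcinol and methyl atratate are bought, and lithium 2,2,6,6-tetramethylpiperidide is charged as a preformed THF solution.

**Route**

Step 1
Reactants: 1 2-methylresorcinol (2-methylbenzene-1,3-diol)
Product: 2 1,3-diisopropoxy-2-methylbenzene
Conditions: 2-bromopropane (3 equiv), K2CO3, DMF, 70 °C
Reagents that add atoms: 2-bromopropane, CC(C)Br
Why: Williamson ether synthesis, in which both phenoxides are alkylated on oxygen by the secondary bromide in a polar aprotic solvent and the excess bromide covers what is lost to elimination.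

Step 2
Reactants: 2 1,3-diisopropoxy-2-methylbenzene
Product: 3 2-(3,5-diisopropoxy-4-methylphenyl)-4,4,5,5-tetramethyl-1,3,2-dioxaborolane
Conditions: B2pin2 (1.0 equiv), [Ir(OMe)(cod)]2 (1.5 mol %), 4,4'-di-tert-butyl-2,2'-bipyridine (3 mol %), THF, 80 °C
Reagents that add atoms: bis(pinacolato)diboron, CC1(C)OB(OC1(C)C)B1OC(C)(C)C(C)(C)O1
Why: Iridium-catalysed aromatic C–H borylation is governed by sterics, and C5 is the only ring C–H of 2 without an ortho substituent, so boron should enter meta to both ether groups.

Step 3
Reactants: 3 2-(3,5-diisopropoxy-4-methylphenyl)-4,4,5,5-tetramethyl-1,3,2-dioxaborolane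
Product: 4 5-chloro-1,3-diisopropoxy-2-methylbenzene
Conditions: CuCl2 (3 equiv), MeOH/H2O (1:1), 90 °C
Reagents that add atoms: copper dichloride CuCl2, [Cu+2].[Cl-].[Cl-]
Why: Copper-mediated chlorodeboronation of an aryl pinacol boronate replaces boron by chlorine at the same carbon, so the position fixed in step 2 is carried over unchanged.

Step 4
Reactants: 4 5-chloro-1,3-diisopropoxy-2-methylbenzene; 5 methyllithium; 6 carbon dioxide
Product: 10 2,4-diisopropoxy-3,6-dimethylbenzoic acid, via ortho-lithiated chloroarene 7 (not isolated), via alkoxyaryne 8 (not isolated), via ortho-alkoxy aryllithium 9 (not isolated)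
Conditions: lithium 2,2,6,6-tetramethylpiperidide (1.2 equiv), THF, −78 °C; CH3Li (3 equiv), −78 → 0 °C; CO2 (excess), −78 °C → rt; aq. HCl
Reagents that add atoms: methyllithium, [Li]C; carbon dioxide, O=C=O
Why: Lithium 2,2,6,6-tetramethylpiperidide removes the ring proton of 4 that lies between chlorine and an ether oxygen (the two such protons are equivalent by symmetry and are the most acidic in the molecule) to give 7, which on warming expels LiCl and becomes aryne 8 with its triple bond across the future C1' and C2'. Methyllithium then adds to the aryne carbon remote from oxygen (C2'), because the inductively withdrawing ether group beside the triple bond distorts it and places the developing carbanion on the carbon next to oxygen, and the resulting C1' aryllithium 9, stabilised by that oxygen, attacks CO2 to form the C1'–CO2H bond. The closest known reaction type is the addition of an organolithium reagent to a 3-alkoxyaryne generated from an ortho-lithiated haloarene ether, followed by carboxylation of the 2-alkoxyaryllithium to a 6-alkyl-2-alkoxybenzoic acid. No ring is closed and no stereocentre is created. The selectivity needed is the orientation of the methyl addition, and it is secured because only one flank of the triple bond carries an ether oxygen while the other carries hydrogen; the bulk of the isopropoxy group reinforces attack at the far carbon. The excess of methyllithium should outrun 9 and the amide base in capturing the aryne and should reconvert liberated 2,2,6,6-tetramethylpiperidine into its lithium amide, so that 9 survives until CO2 is admitted.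

Step 5
Reactants: 10 2,4-diisopropoxy-3,6-dimethylbenzoic acid
Product: 11 3-chloro-4,6-diisopropoxy-2,5-dimethylbenzoic acid
Conditions: SO2Cl2 (1.05 equiv), CH2Cl2, 0 °C → rt, dark
Reagents that add atoms: sulfuryl chloride, O=S(=O)(Cl)Cl
Why: Electrophilic aromatic chlorination at the single remaining ring C–H (C3' of ring B), which is ortho to the C4' ether oxygen and para to the C6' ether oxygen, with light excluded to suppress benzylic chlorination.

Step 6
Reactants: 12 methyl 2,4-dihydroxy-3,6-dimethylbenzoate (methyl atratate)
Product: 13 methyl 3-formyl-4,6-dihydroxy-2,5-dimethylbenzoate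
Conditions: Cl2CHOCH3 (1.5 equiv), TiCl4 (3 equiv), CH2Cl2, 0 °C → rt; aq. HCl
Reagents that add atoms: dichloromethyl methyl ether, COC(Cl)Cl; water, O
Why: Rieche formylation, in which the titanium phenoxide directs the electrophile to the only open ring position (C5 of ring A, ortho to the C4 hydroxyl and para to the C2 hydroxyl) and hydrolysis of the chloro ether releases the aldehyde.

Step 7
Reactants: 13 methyl 3-formyl-4,6-dihydroxy-2,5-dimethylbenzoate
Product: 14 methyl 2,4-dihydroxy-3,5,6-trimethylbenzoate
Conditions: Et3SiH (3 equiv), CF3CO2H, rt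
Reagents that add atoms: none
Why: Ionic hydrogenation, in which the protonated aldehyde takes hydride from the silane, the benzylic alcohol ionises to a cation stabilised by the ortho and para hydroxyls, and a second hydride gives the C5 methyl group while the ester is left alone.

Step 8
Reactants: 11 3-chloro-4,6-diisopropoxy-2,5-dimethylbenzoic acid; 14 methyl 2,4-dihydroxy-3,5,6-trimethylbenzoate
Product: 16 methyl 4-[(3-chloro-4,6-diisopropoxy-2,5-dimethylbenzoyl)oxy]-2-hydroxy-3,5,6-trimethylbenzoate, via mixed trifluoroacetic anhydride 15 (not isolated)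
Conditions: (CF3CO)2O (4 equiv), toluene, rt; aq. NaHCO3
Reagents that add atoms: none
Why: Trifluoroacetic anhydride-mediated esterification through a mixed anhydride with acylium character, the standard depside coupling for benzoic acids with two ortho substituents; the C4 hydroxyl of 14 should react in preference to the C2 hydroxyl, which is hydrogen-bonded to the ester carbonyl, and ring A has no free carbon for C-acylation.

Step 9
Reactants: 16 methyl 4-[(3-chloro-4,6-diisopropoxy-2,5-dimethylbenzoyl)oxy]-2-hydroxy-3,5,6-trimethylbenzoate
Product: 17 methyl 4-[(3-chloro-4,6-dihydroxy-2,5-dimethylbenzoyl)oxy]-2-hydroxy-3,5,6-trimethylbenzoate (the target)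
Conditions: BCl3 (1 M in CH2Cl2, 5 equiv), CH2Cl2, −78 → 0 °C; H2O
Reagents that add atoms: none
Why: Lewis acid dealkylation of aryl isopropyl ethers, in which BCl3 complexes each ether oxygen and the secondary alkyl group leaves as 2-chloropropane at low temperature; the methyl ester, the aryl ester and the aryl chloride should not react, and no free ring carbon is available for re-alkylation.

**Compound list**

1 | 2-methylresorcinol (2-methylbenzene-1,3-diol) | Cc1c(O)cccc1O | starting material
2 | 1,3-diisopropoxy-2-methylbenzene | Cc1c(OC(C)C)cccc1OC(C)C | intermediate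
3 | 2-(3,5-diisopropoxy-4-methylphenyl)-4,4,5,5-tetramethyl-1,3,2-dioxaborolane | Cc1c(OC(C)C)cc(cc1OC(C)C)B1OC(C)(C)C(C)(C)O1 | intermediate
4 | 5-chloro-1,3-diisopropoxy-2-methylbenzene (key-step precursor) | Cc1c(OC(C)C)cc(Cl)cc1OC(C)C | intermediate
5 | methyllithium | [Li]C | starting material
6 | carbon dioxide | O=C=O | starting material
7 | (6-chloro-2,4-diisopropoxy-3-methylphenyl)lithium | [Li]c1c(Cl)cc(OC(C)C)c(C)c1OC(C)C | intermediate
8 | 3,5-diisopropoxy-4-methylbenzyne (1,2-didehydro-3,5-diisopropoxy-4-methylbenzene) | CC(C)OC1=CC#CC(OC(C)C)=C1C | intermediate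
9 | (2,4-diisopropoxy-3,6-dimethylphenyl)lithium | [Li]c1c(C)cc(OC(C)C)c(C)c1OC(C)C | intermediate
10 | 2,4-diisopropoxy-3,6-dimethylbenzoic acid (key-step product) | Cc1cc(OC(C)C)c(C)c(OC(C)C)c1C(=O)O | intermediate
11 | 3-chloro-4,6-diisopropoxy-2,5-dimethylbenzoic acid | Cc1c(Cl)c(OC(C)C)c(C)c(OC(C)C)c1C(=O)O | intermediate
12 | methyl 2,4-dihydroxy-3,6-dimethylbenzoate (methyl atratate) | COC(=O)c1c(C)cc(O)c(C)c1O | starting material
13 | methyl 3-formyl-4,6-dihydroxy-2,5-dimethylbenzoate | COC(=O)c1c(C)c(C=O)c(O)c(C)c1O | intermediate
14 | methyl 2,4-dihydroxy-3,5,6-trimethylbenzoate | COC(=O)c1c(C)c(C)c(O)c(C)c1O | intermediate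
15 | 3-chloro-4,6-diisopropoxy-2,5-dimethylbenzoic trifluoroacetic anhydride | Cc1c(Cl)c(OC(C)C)c(C)c(OC(C)C)c1C(=O)OC(=O)C(F)(F)F | intermediate
16 | methyl 4-[(3-chloro-4,6-diisopropoxy-2,5-dimethylbenzoyl)oxy]-2-hydroxy-3,5,6-trimethylbenzoate | COC(=O)c1c(C)c(C)c(OC(=O)c2c(C)c(Cl)c(OC(C)C)c(C)c2OC(C)C)c(C)c1O | intermediate
17 | methyl 4-[(3-chloro-4,6-dihydroxy-2,5-dimethylbenzoyl)oxy]-2-hydroxy-3,5,6-trimethylbenzoate | COC(=O)c1c(C)c(C)c(OC(=O)c2c(C)c(Cl)c(O)c(C)c2O)c(C)c1O | target

**Step count and risks**

Total step count: 9. Longest linear sequence: 7 (steps 1, 2, 3, 4, 5, 8, 9); steps 6 and 7 prepare the ring A partner.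

The three steps most likely to fail:

Step 4. The aryne may be captured by the aryllithium it has just produced or by the amide base instead of by methyllithium, and proton transfer from the liberated amine may quench the C1' anion before CO2 arrives. Either process would give biaryls or the non-carboxylated arene. The fallback installs the methyl group by cross-coupling and the carboxyl carbon by electrophilic substitution. Setting out from 4, a Suzuki–Miyaura methylation (trimethylboroxine, Pd(OAc)2, SPhos, K3PO4, toluene/H2O, 100 °C) would give 1,3-diisopropoxy-2,5-dimethylbenzene F1. Vilsmeier–Haack formylation (POCl3, DMF, then aqueous NaOAc) at one of its two equivalent ring positions, each ortho and para to an ether oxygen, would give 2,4-diisopropoxy-3,6-dimethylbenzaldehyde F2. Pinnick oxidation (NaClO2, NaH2PO4, 2-methyl-2-butene, t-BuOH/H2O) would bring the route back at 10.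

Step 8. Acyl transfer from a benzoic acid with two ortho substituents to a phenol flanked by two methyl groups may stall at the mixed anhydride, or part of the acyl group may be delivered to the hydrogen-bonded C2 hydroxyl. The fallback replaces the acid-promoted mixed anhydride by a base-mediated acylation with an isolated acyl chloride. Setting out from 11, oxalyl chloride with catalytic DMF in CH2Cl2 would give 3-chloro-4,6-diisopropoxy-2,5-dimethylbenzoyl chloride F3. Heating F3 with 14 in pyridine containing catalytic 4-(dimethylamino)pyridine would acylate the more acidic, non-chelated C4 hydroxyl and bring the route back at 16.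

Step 9. Cleavage of the O4' ether, which has no carbonyl neighbour to assist, may lag behind that of the O6' ether, and forcing the reaction may begin to erode the aryl ester or the methyl ester. The fallback moves the ether cleavage ahead of the coupling and changes the protecting group. Setting out from 11, BCl3 in CH2Cl2 would give 3-chloro-4,6-dihydroxy-2,5-dimethylbenzoic acid F4, with no ester present at that stage. Benzyl bromide and K2CO3 in DMF would give benzyl 4,6-bis(benzyloxy)-3-chloro-2,5-dimethylbenzoate F5, and KOH in aqueous DMSO would give 4,6-bis(benzyloxy)-3-chloro-2,5-dimethylbenzoic acid F6. Coupling of F6 with 14 under the conditions of step 8 would pass through 4,6-bis(benzyloxy)-3-chloro-2,5-dimethylbenzoic trifluoroacetic anhydride F7 and give methyl 4-{[4,6-bis(benzyloxy)-3-chloro-2,5-dimethylbenzoyl]oxy}-2-hydroxy-3,5,6-trimethylbenzoate F8. Hydrogenolysis (H2 at 1 atm, palladium on carbon, ethyl acetate, rt, stopped once two equivalents are taken up so that the aryl chloride is kept) would bring the route back at 17.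

**Further compounds**

F1 | step 4 | 1,3-diisopropoxy-2,5-dimethylbenzene | Cc1cc(OC(C)C)c(C)c(OC(C)C)c1
F2 | step 4 | 2,4-diisopropoxy-3,6-dimethylbenzaldehyde | Cc1cc(OC(C)C)c(C)c(OC(C)C)c1C=O
F3 | step 8 | 3-chloro-4,6-diisopropoxy-2,5-dimethylbenzoyl chloride | Cc1c(Cl)c(OC(C)C)c(C)c(OC(C)C)c1C(=O)Cl
F4 | step 9 | 3-chloro-4,6-dihydroxy-2,5-dimethylbenzoic acid | Cc1c(Cl)c(O)c(C)c(O)c1C(=O)O
F5 | step 9 | benzyl 4,6-bis(benzyloxy)-3-chloro-2,5-dimethylbenzoate | Cc1c(Cl)c(OCc2ccccc2)c(C)c(OCc2ccccc2)c1C(=O)OCc1ccccc1
F6 | step 9 | 4,6-bis(benzyloxy)-3-chloro-2,5-dimethylbenzoic acid | Cc1c(Cl)c(OCc2ccccc2)c(C)c(OCc2ccccc2)c1C(=O)O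
F7 | step 9 | 4,6-bis(benzyloxy)-3-chloro-2,5-dimethylbenzoic trifluoroacetic anhydride | Cc1c(Cl)c(OCc2ccccc2)c(C)c(OCc2ccccc2)c1C(=O)OC(=O)C(F)(F)F
F8 | step 9 | methyl 4-{[4,6-bis(benzyloxy)-3-chloro-2,5-dimethylbenzoyl]oxy}-2-hydroxy-3,5,6-trimethylbenzoate | COC(=O)c1c(C)c(C)c(OC(=O)c2c(C)c(Cl)c(OCc3ccccc3)c(C)c2OCc2ccccc2)c(C)c1O
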